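# Total synthesis of (1R,3S)-5-(4,5-dimethoxy-7-methylnaphthalen-1-yl)-6,8-dimethoxy-1,2,3-trimethyl-1,2,3,4-tetrahydroisoquinoline (30)

## Analysis of the target

Compound 30 consists of two aromatic units joined by one C–C bond. One is a 6,8-dimethoxy-1,2,3-trimethyl-1,2,3,4-tetrahydroisoquinoline and the other a 4,5-dimethoxy-7-methylnaphthalene, linked from isoquinoline C5 to naphthalene C1 (naphthalene numbered from the biaryl carbon). The only stereocentres are C1 (R) and C3 (S) of the nitrogen ring; they stand 1,3 to each other across N2 and carry their methyl groups on the same face, so the relation to be set is cis. The biaryl bond is flanked by the C6 methoxy group and the C4 methylene on one side and by C2–H and the peri C8–H on the other. This makes it a hindered, slowly rotating axis whose configuration the structure leaves open. The four aryl methyl ethers are robust, but both arenes are very electron-rich and open to oxidants and electrophiles, and the benzylic tertiary amine is basic, nucleophilic and oxidisable at C1. The difficulty lies in making the crowded C5–C1 bond and in placing three substituents correctly on the naphthalene, not in the two stereocentres, which substrate-controlled imine reduction can set. The strategy rests on the naphthalene ring that carries the axis (C1, C2, C3, C4, C4a, C8a): C1 bears the isoquinoline, C4 para to it bears a methoxy group, C2 and C3 are unsubstituted, and the C4a–C8a edge belongs to a benzo ring with methoxy at C5 and methyl at C7. Read this way, C1–C4 are the diene carbons of a 6-aryl-3-methoxy-2-pyrone and C4a/C8a are the triply bonded carbons of 3-methoxy-5-methylbenzyne, so the ring can be grown on C5 by cycloaddition and loss of CO2 instead of being attached by cross-coupling.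

## Retrosynthetic reasoning

**30 ⇒ 29 (N-methyl carbon).** The target is traced back to the methyl carbamate 29, whose carbonyl carbon becomes the N-methyl carbon on full hydride reduction. The cut is made here because the preceding step involves an aryne. A tertiary amine would add to an aryne through nitrogen, whereas an acylated nitrogen does not. The gain is a protecting group that never has to be removed. The forward step only has to reduce one carbamate in a molecule that otherwise holds aryl ethers.

**29 ⇒ 18 + 26 (naphthalene C4–C4a and C1–C8a).** Both bonds are cut together.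
- This removes the benzo ring as the aryne 27, stored as the silyl triflate 26.
- It leaves C1–C4 as the diene of pyrone 18, in which an O–C(=O) bridge joins C1 and C4.
- Cutting the C5–C1 biaryl bond instead would demand a coupling of two arenes that together carry three ortho substituents and a peri hydrogen.
- Cutting the ring keeps that bond in place from a stage at which its carbon was still sp-hybridised.
- Forward, the cycloaddition through the bridged lactone 28 must occur at a shielded diene terminus and in one orientation, with pyrone C6 bound to the aryne carbon remote from the methoxy group.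
- The cycloreversion that expels the bridge then delivers the ring already aromatic.

**26 ⇒ 24 ⇒ 20 ⇒ 19 (C–Si and O–S bonds).** The silyl group of 26 sits between two oxygen substituents. This is the position that two cooperating directing groups activate for lithiation. The phenol 19 is therefore turned into the carbamate 20, which directs metalation (through 21, 22 and 23) to give 24. The same carbamate is later exchanged for the sulfonate through phenol 25 in one operation. Electrophilic halogenation of 19 would go para to oxygen and was not considered for that reason.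

**18 ⇒ 17 ⇒ 16 (pyrone O1–C6).** Opening the lactone at the ring oxygen gives the enynoic acid 17 and its methyl ester 16. In both, pyrone C5 and C6 are the two alkyne carbons. The forward reaction is a 6-endo closure of the carboxyl oxygen onto the aryl-bearing alkyne carbon. The ortho- and para-methoxy groups of the isoquinoline arene stabilise positive charge at exactly that carbon, so the substrate supports the wanted mode.

**16 ⇒ 11 + 15 (C5–C(sp)).** The carbon that later becomes naphthalene C1 is attached to C5 as an alkyne terminus. An alkyne has no steric demand next to the two ortho substituents. An aryl iodide is chosen over a bromide because oxidative addition to this electron-rich, doubly ortho-substituted ring would otherwise be slow.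

**15 ⇒ 14 ⇒ 12 + 13 (C=C of the enyne).** Only the isomer with ester and alkyne on the same side of the double bond can close to the six-membered lactone, and it is not the thermodynamically preferred one. The olefination is therefore not run on an aldehyde attached to the chiral isoquinoline. It is run on the small silyl ynal 12 with phosphonate 13. The isomers can then be separated on cheap achiral material, and only the correct isomer 14, desilylated to 15, enters the main line.

**11 ⇒ 10 ⇒ 9 (C5–I and N–C(=O)).** C5 is ortho to one methoxy group and para to the other, while C7 lies between both, so electrophilic iodination of 10 should choose C5. Acylation of 9 comes first so that the nitrogen is inert towards the iodinating agent.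

**9 ⇒ 8 ⇒ 7 (C1–H and C1–C8a).** The C1 stereocentre is set by hydride addition to the cyclic imine 8 under control of the C3 methyl group. The imine arises by cyclodehydration of acetamide 7 onto either of two equivalent, doubly activated ring positions, so no regiochemical question arises.

**7 ⇒ 5 ⇒ 4 ⇒ 1 + 2 (C3–N and C4–aryl).** The C3 stereocentre is bought. Epoxide 2 is opened at its unsubstituted carbon by the Grignard reagent 3 made from bromide 1, giving alcohol 4 with its centre untouched. One inversion with azide gives 5 with the S configuration needed. Reduction via amine 6 with in situ acetylation gives 7.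

## Alternatives that were turned down

**Alternative 1:** Here the central benzene ring of the isoquinoline (C4a, C5, C6, C7, C8, C8a) is taken apart rather than the naphthalene.
- *Disconnection.* Cutting C4a–C8a and C6–C7 leads to methyl acetoacetate (A1) and to A2, an α-naphthyl α,β-unsaturated ester carrying the Boc-protected (S)-2-aminopropyl chain on its β-carbon.
- *Forward key step.* Under alkoxide base the active methylene of A1 adds to the β-carbon of A2. The terminal methyl carbon of A1 is then acylated by the ester of A2, closing the cyclohexane-1,3-dione A3.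
- *For it.* The reagents are cheap and C3 comes from the chiral pool. The aryl–ring bond is present from the start as an arylacetic ester bond. The naphthalene substitution pattern raises no orientation question, and on this point it is stronger than the chosen route.
- *Against it.* A2 is a trisubstituted acceptor whose twisted α-naphthyl group shields the β-carbon, and its acidic γ-hydrogens invite deconjugation by the same base, so the reversible Michael step is poorly driven.
- *After A3.* The ring must still be oxidised to the aromatic level beside an electron-rich naphthalene and O-methylated twice. Its ester must then be converted into the C1 unit, the nitrogen ring closed, C1 reduced cis and the nitrogen methylated.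
- *Comparison.* That is a long tail after the key step. The chosen route needs one step after its key step and forms its new ring directly at the aromatic level.

**Alternative 2:** The same naphthalene ring as in the chosen route is formed, but by anionic annulation.
- *Disconnection.* Cutting C1–C2 and C3–C4 leads to the diarylmethane benzoate A4 and methyl acrylate (A5).
- *Forward key step.* A lithium amide base deprotonates the diarylmethyl position of A4. The anion adds to A5 and the resulting ester enolate closes onto the benzoate, giving the tetralone β-keto ester A6 with the isoquinoline already on the future C1.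
- *For it.* The orientation of the two halves is fixed by connectivity, a clear advantage over the chosen route, where it rests on polar and steric bias. The tertiary amine can also be carried unprotected.
- *Against it.* The carbanion is flanked by ortho substituents on both aryl groups and must create a congested tertiary centre, in competition with anionic polymerisation of A5.
- *After A6.* The extra ester carbon must be lost, and dehydrogenation and O-methylation must follow. The dehydrogenation has to be run beside a benzylic tertiary amine whose C1–H is itself oxidisable, which endangers the C1 stereocentre. A4 also still needs a C–C bond to be made at hindered C5.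
- *Comparison.* In exchange for its weaker regiochemical guarantee, the chosen route offers the correct oxidation level at ring closure and no oxidant in the presence of the amine.

**Alternative 3:** The nitrogen ring is closed last by cutting N2–C3.
- *Disconnection.* This leads to the (R)-1-arylethylamine A7, which bears an ortho-allyl group and the complete naphthyl substituent.
- *Forward key step.* A lanthanide amide catalyst brings about intramolecular Markovnikov hydroamination in a 6-exo sense. This gives the secondary amine A8 with C3 cis to C1 through a chair-like transition state.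
- *For it.* The step is atom-economical and cis-2,6 selectivity is typical of this ring size. Only N-methylation remains afterwards, so the end game is as short as in the chosen route.
- *Against it.* The strategy does nothing for the hard bond, because the hindered biaryl must be made earlier by conventional cross-coupling. C1 needs an asymmetric step of its own. The C1 methyl group next to the C8 methoxy group prefers a pseudo-axial position, which undermines the chair model behind the cis prediction. Four methoxy groups can also bind the oxophilic catalyst, and the allyl group can isomerise into conjugation.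
- *Comparison.* The chosen route settles the cis relation early, on a simple substrate, and spends its risk on the bond that is actually difficult.

Key step: step 16

Assumption: the target structure specifies no configuration at the biaryl axis, so 29 and 30 are taken as the mixture of the two atropo-diastereomers, to be separated at the end if one of them is wanted.

## Steps

Step 1
Reactants: 1 1-bromo-3,5-dimethoxybenzene; 2 (R)-propylene oxide
Product: 4 (2R)-1-(3,5-dimethoxyphenyl)propan-2-ol, via 3,5-dimethoxyphenylmagnesium bromide 3 (not isolated)
Conditions: Mg, THF, reflux; then CuI (10 mol%), 2, THF, −30 → 0 °C; aq. NH4Cl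
Reagents that add atoms: none
Why: Copper-catalysed opening of a terminal epoxide by an aryl Grignard reagent occurs by SN2 attack at the unsubstituted carbon, so the C–O stereocentre of 2 is not touched and 4 keeps the R configuration.

Step 2
Reactants: 4 (2R)-1-(3,5-dimethoxyphenyl)propan-2-ol
Product: 5 1-[(2S)-2-azidopropyl]-3,5-dimethoxybenzene
Conditions: PPh3, DIAD, (PhO)2P(O)N3, THF, 0 °C → rt
Reagents that add atoms: diphenylphosphoryl azide, [N-]=[N+]=NP(=O)(Oc1ccccc1)Oc1ccccc1
Why: Mitsunobu azidation: the alkoxyphosphonium ion of the secondary alcohol is displaced by azide in an SN2 step with inversion, turning R into the S configuration required at C3 of the target.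

Step 3
Reactants: 5 1-[(2S)-2-azidopropyl]-3,5-dimethoxybenzene
Product: 7 N-[(2S)-1-(3,5-dimethoxyphenyl)propan-2-yl]acetamide, via primary amine 6 (not isolated)
Conditions: H2 (1 atm), Pd/C, Ac2O, EtOAc, rt
Reagents that add atoms: acetic anhydride, CC(=O)OC(C)=O
Why: Catalytic hydrogenation of the azide releases N2 and gives amine 6, which is acetylated as it forms; no bond to the stereocentre is broken.

Step 4
Reactants: 7 N-[(2S)-1-(3,5-dimethoxyphenyl)propan-2-yl]acetamide
Product: 8 (3S)-6,8-dimethoxy-1,3-dimethyl-3,4-dihydroisoquinoline
Conditions: POCl3, MeCN, reflux; then aq. NaOH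
Reagents that add atoms: none
Why: Bischler–Napieralski cyclodehydration: the activated amide is attacked by a ring carbon that is ortho to one methoxy group and para to the other. The two candidate positions are equivalent, so one regioisomer results, and C3 is a spectator.

Step 5
Reactants: 8 (3S)-6,8-dimethoxy-1,3-dimethyl-3,4-dihydroisoquinoline
Product: 9 (1R,3S)-6,8-dimethoxy-1,3-dimethyl-1,2,3,4-tetrahydroisoquinoline
Conditions: NaBH4, MeOH, −20 → 0 °C
Reagents that add atoms: none
Why: Substrate-controlled hydride reduction of a cyclic imine: hydride approaches C1 of the half-chair from the face opposite the C3 methyl group. The new C1–H is therefore anti to that methyl group and the two methyl groups end up cis (1R,3S). Any trans isomer is removed by chromatography here or at 10.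

Step 6
Reactants: 9 (1R,3S)-6,8-dimethoxy-1,3-dimethyl-1,2,3,4-tetrahydroisoquinoline
Product: 10 methyl (1R,3S)-6,8-dimethoxy-1,3-dimethyl-3,4-dihydroisoquinoline-2(1H)-carboxylate
Conditions: ClCO2Me, K2CO3, CH2Cl2/H2O, 0 °C → rt
Reagents that add atoms: methyl chloroformate, COC(=O)Cl
Why: Schotten–Baumann acylation of the secondary amine. The small chloroformate tolerates the two flanking methyl-bearing carbons, and the carbamate removes nitrogen nucleophilicity for steps 7 to 16 while holding the future N-methyl carbon.

Step 7
Reactants: 10 methyl (1R,3S)-6,8-dimethoxy-1,3-dimethyl-3,4-dihydroisoquinoline-2(1H)-carboxylate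
Product: 11 methyl (1R,3S)-5-iodo-6,8-dimethoxy-1,3-dimethyl-3,4-dihydroisoquinoline-2(1H)-carboxylate
Conditions: NIS (1.0 equiv), CF3CO2H (cat.), MeCN, 0 °C → rt, dark
Reagents that add atoms: N-iodosuccinimide, O=C1CCC(=O)N1I
Why: Electrophilic aromatic iodination of a dimethoxyarene. C5 is para to the C8 methoxy group and ortho to the C6 methoxy group, whereas C7 is wedged between both, so the usual para preference and sterics both point to C5.

Step 8
Reactants: 12 3-(trimethylsilyl)propynal; 13 methyl 2-(dimethoxyphosphoryl)-2-methoxyacetate
Product: 14 methyl (E)-2-methoxy-5-(trimethylsilyl)pent-2-en-4-ynoate (ester and alkynyl group on the same side of the double bond)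
Conditions: KN(SiMe3)2, 18-crown-6, THF, −78 °C; chromatographic separation of the E isomer
Reagents that add atoms: none
Why: Horner–Wadsworth–Emmons olefination; both geometrical isomers are to be expected. The dissociated potassium enolate at low temperature keeps the addition kinetic and should raise the share of the isomer with ester cis to the slim alkynyl group. That isomer is isolated here on a cheap achiral fragment, recognisable by the NOE between the vinyl hydrogen and the enol ether methyl group.

Step 9
Reactants: 14 methyl (E)-2-methoxy-5-(trimethylsilyl)pent-2-en-4-ynoate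
Product: 15 methyl (E)-2-methoxypent-2-en-4-ynoate
Conditions: Bu4NF, AcOH, THF, 0 °C
Reagents that add atoms: none
Why: Fluoride-induced protodesilylation of an alkynylsilane. The acetic acid buffer suppresses basic conjugate addition to the enynoate, so the alkene geometry should be kept; 15 is used promptly as a solution.

Step 10
Reactants: 11 methyl (1R,3S)-5-iodo-6,8-dimethoxy-1,3-dimethyl-3,4-dihydroisoquinoline-2(1H)-carboxylate; 15 methyl (E)-2-methoxypent-2-en-4-ynoate
Product: 16 methyl (1R,3S)-5-[(3E)-4,5-dimethoxy-5-oxopent-3-en-1-yn-1-yl]-6,8-dimethoxy-1,3-dimethyl-3,4-dihydroisoquinoline-2(1H)-carboxylate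
Conditions: PdCl2(PPh3)2 (5 mol%), CuI (10 mol%), Et3N, THF, rt → 45 °C, degassed
Reagents that add atoms: none
Why: Sonogashira coupling: the iodide allows oxidative addition to zerovalent palladium despite the electron-rich, doubly ortho-substituted ring, and the linear alkynyl partner has no steric demand. A tertiary amine base does not add to the enynoate, so the E geometry is carried through.

Step 11
Reactants: 16 methyl (1R,3S)-5-[(3E)-4,5-dimethoxy-5-oxopent-3-en-1-yn-1-yl]-6,8-dimethoxy-1,3-dimethyl-3,4-dihydroisoquinoline-2(1H)-carboxylate
Product: 17 (2E)-5-[(1R,3S)-6,8-dimethoxy-2-(methoxycarbonyl)-1,3-dimethyl-1,2,3,4-tetrahydroisoquinolin-5-yl]-2-methoxypent-2-en-4-ynoic acid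
Conditions: LiOH, THF/H2O, rt; then 1 M HCl to pH 3, 0 °C
Reagents that add atoms: lithium hydroxide, [Li+].[OH-]
Why: Saponification of the unhindered methyl ester. The hindered N,N-dialkyl carbamate is far less electrophilic and survives, and the enol ether oxygen lowers the electrophilicity of the β-carbon, so hydroxide does not add there and the geometry holds.

Step 12
Reactants: 17 (2E)-5-[(1R,3S)-6,8-dimethoxy-2-(methoxycarbonyl)-1,3-dimethyl-1,2,3,4-tetrahydroisoquinolin-5-yl]-2-methoxypent-2-en-4-ynoic acid
Product: 18 methyl (1R,3S)-6,8-dimethoxy-5-(3-methoxy-2-oxo-2H-pyran-6-yl)-1,3-dimethyl-3,4-dihydroisoquinoline-2(1H)-carboxylate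
Conditions: ZnBr2 (20 mol%), THF, rt → 45 °C
Reagents that add atoms: none
Why: Lewis-acid-catalysed 6-endo-dig cycloisomerisation of a 2-en-4-ynoic acid with the acid cis to the alkyne; ZnBr2 is the promoter known to favour pyranones over alkylidene butenolides. The ortho/para-dimethoxyaryl group, standing perpendicular to the enyne plane, stabilises the in-plane positive charge at the carbon being attacked, which reinforces the 6-endo mode.

Step 13
Reactants: 19 3-methoxy-5-methylphenol
Product: 20 3-methoxy-5-methylphenyl isopropylcarbamate
Conditions: iPrNCO, Et3N (cat.), CH2Cl2, rt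
Reagents that add atoms: isopropyl isocyanate, CC(C)N=C=O
Why: Base-catalysed addition of a phenol to an isocyanate. It installs a strong ortho-directing group that can later be removed under mild, non-acidic conditions.

Step 14
Reactants: 20 3-methoxy-5-methylphenyl isopropylcarbamate
Product: 24 3-methoxy-5-methyl-2-(trimethylsilyl)phenyl isopropylcarbamate, via N-silyl carbamate 21 (not isolated), via aryllithium 22 (not isolated), via bis-silyl carbamate 23 (not isolated)
Conditions: TBSOTf, TMEDA, Et2O, 0 °C → rt; n-BuLi, TMEDA, −78 °C; TMSCl, −78 °C → rt; aq. NaHSO4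
Reagents that add atoms: chlorotrimethylsilane, C[Si](C)(C)Cl
Why: Directed ortho-metalation: transient N-silylation masks the N–H. Lithiation then occurs at C2, the one position activated by both the carbamate and the methoxy group, faster than at C6 or at the benzylic methyl group at −78 °C. The acidic work-up cleaves only the labile N–Si bond.

Step 15
Reactants: 24 3-methoxy-5-methyl-2-(trimethylsilyl)phenyl isopropylcarbamate
Product: 26 3-methoxy-5-methyl-2-(trimethylsilyl)phenyl trifluoromethanesulfonate, via silylphenol 25 (not isolated)
Conditions: DBU, Et2NH, MeCN, 40 °C; then PhNTf2, rt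
Reagents that add atoms: N-phenylbis(trifluoromethanesulfonimide), O=S(=O)(N(c1ccccc1)S(=O)(=O)C(F)(F)F)C(F)(F)F
Why: E1cB cleavage of the N–H carbamate releases the phenoxide, and diethylamine traps the isocyanate as a urea. The phenoxide is triflated in the same flask, so the acid-sensitive aryl–silicon bond never meets protic acid.

Step 16
Reactants: 18 methyl (1R,3S)-6,8-dimethoxy-5-(3-methoxy-2-oxo-2H-pyran-6-yl)-1,3-dimethyl-3,4-dihydroisoquinoline-2(1H)-carboxylate; 26 3-methoxy-5-methyl-2-(trimethylsilyl)phenyl trifluoromethanesulfonate
Product: 29 methyl (1R,3S)-5-(4,5-dimethoxy-7-methylnaphthalen-1-yl)-6,8-dimethoxy-1,3-dimethyl-3,4-dihydroisoquinoline-2(1H)-carboxylate, via 3-methoxy-5-methylbenzyne 27 (not isolated), via bridged lactone 28 (not isolated)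
Conditions: CsF (4 equiv), 26 (2 equiv, slow addition), MeCN, rt → 50 °C
Reagents that add atoms: none
Why: Fluoride attacks the silicon of 26 and the resulting aryl anion expels triflate, releasing aryne 27 slowly under neutral conditions. Aryne 27 serves as the 2π partner and pyrone 18 as the 4π partner in a concerted but asynchronous [4+2] cycloaddition across pyrone C3 and C6, which forms naphthalene C4–C4a and C1–C8a and gives bridged lactone 28; retro-[4+2] loss of CO2 follows at once because it creates an aromatic ring. The closest known reaction type is the Diels–Alder reaction of arynes with 2-pyrones followed by decarboxylative cycloreversion to naphthalenes, and only the degree of hindrance at pyrone C6 is unusual here. The one new ring (naphthalene C1–C4, C4a, C8a) is thus closed by intermolecular cycloaddition and emerges at the aromatic oxidation level. No lasting stereocentre is created: the two bridgehead centres of 28 vanish with CO2, C1 and C3 of the isoquinoline are spectators, and the sense of the new axis is not controlled. The selectivity needed is orientation: the methoxy group next to the triple bond of 27 polarises it inductively so that the remote carbon (future C8a) is the electrophilic end, and the 3-methoxy group of 18 raises electron density and HOMO coefficient at the vinylogous diene terminus C6, so C6–C8a bonding should lead. Sterics point the same way, since the opposite orientation would force the perpendicular isoquinoline into a peri contact with the aryne methoxy group, whereas the wanted one only brings two methoxy groups together. Chemoselectivity is secured by the carbamate, which removes nitrogen nucleophilicity, and by the absence of any O–H or N–H bond in 18.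

Step 17
Reactants: 29 methyl (1R,3S)-5-(4,5-dimethoxy-7-methylnaphthalen-1-yl)-6,8-dimethoxy-1,3-dimethyl-3,4-dihydroisoquinoline-2(1H)-carboxylate
Product: 30 (1R,3S)-5-(4,5-dimethoxy-7-methylnaphthalen-1-yl)-6,8-dimethoxy-1,2,3-trimethyl-1,2,3,4-tetrahydroisoquinoline
Conditions: LiAlH4, THF, reflux; then Na2SO4·10H2O
Reagents that add atoms: none
Why: Exhaustive hydride reduction of a carbamate runs through the formamide and iminium stages and turns N–CO2Me into N–CH3. Aryl methyl ethers and both stereocentres are inert to the reagent.

## Compound list

1 | 1-bromo-3,5-dimethoxybenzene | COc1cc(Br)cc(OC)c1 | starting material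
2 | (R)-propylene oxide | C[C@@H]1CO1 | starting material
3 | 3,5-dimethoxyphenylmagnesium bromide | COc1cc([Mg]Br)cc(OC)c1 | intermediate
4 | (2R)-1-(3,5-dimethoxyphenyl)propan-2-ol | COc1cc(C[C@@H](C)O)cc(OC)c1 | intermediate
5 | 1-[(2S)-2-azidopropyl]-3,5-dimethoxybenzene | COc1cc(C[C@H](C)N=[N+]=[N-])cc(OC)c1 | intermediate
6 | (2S)-1-(3,5-dimethoxyphenyl)propan-2-amine | COc1cc(C[C@H](C)N)cc(OC)c1 | intermediate
7 | N-[(2S)-1-(3,5-dimethoxyphenyl)propan-2-yl]acetamide | COc1cc(C[C@H](C)NC(C)=O)cc(OC)c1 | intermediate
8 | (3S)-6,8-dimethoxy-1,3-dimethyl-3,4-dihydroisoquinoline | COc1cc(OC)c2c(c1)C[C@H](C)N=C2C | intermediate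
9 | (1R,3S)-6,8-dimethoxy-1,3-dimethyl-1,2,3,4-tetrahydroisoquinoline | COc1cc(OC)c2c(c1)C[C@H](C)N[C@@H]2C | intermediate
10 | methyl (1R,3S)-6,8-dimethoxy-1,3-dimethyl-3,4-dihydroisoquinoline-2(1H)-carboxylate | COc1cc(OC)c2c(c1)C[C@H](C)N(C(=O)OC)[C@@H]2C | intermediate
11 | methyl (1R,3S)-5-iodo-6,8-dimethoxy-1,3-dimethyl-3,4-dihydroisoquinoline-2(1H)-carboxylate | COc1cc(OC)c2c(c1I)C[C@H](C)N(C(=O)OC)[C@@H]2C | intermediate
12 | 3-(trimethylsilyl)propynal | C[Si](C)(C)C#CC=O | starting material
13 | methyl 2-(dimethoxyphosphoryl)-2-methoxyacetate | COC(C(=O)OC)P(=O)(OC)OC | starting material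
14 | methyl (E)-2-methoxy-5-(trimethylsilyl)pent-2-en-4-ynoate | C[Si](C)(C)C#C/C=C(/OC)C(=O)OC | intermediate
15 | methyl (E)-2-methoxypent-2-en-4-ynoate | C#C/C=C(/OC)C(=O)OC | intermediate
16 | methyl (1R,3S)-5-[(3E)-4,5-dimethoxy-5-oxopent-3-en-1-yn-1-yl]-6,8-dimethoxy-1,3-dimethyl-3,4-dihydroisoquinoline-2(1H)-carboxylate | COc1cc(OC)c2c(c1C#C/C=C(/OC)C(=O)OC)C[C@H](C)N(C(=O)OC)[C@@H]2C | intermediate
17 | (2E)-5-[(1R,3S)-6,8-dimethoxy-2-(methoxycarbonyl)-1,3-dimethyl-1,2,3,4-tetrahydroisoquinolin-5-yl]-2-methoxypent-2-en-4-ynoic acid | COc1cc(OC)c2c(c1C#C/C=C(/OC)C(=O)O)C[C@H](C)N(C(=O)OC)[C@@H]2C | intermediate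
18 | methyl (1R,3S)-6,8-dimethoxy-5-(3-methoxy-2-oxo-2H-pyran-6-yl)-1,3-dimethyl-3,4-dihydroisoquinoline-2(1H)-carboxylate | COc1cc(OC)c2c(c1-c1ccc(OC)c(=O)o1)C[C@H](C)N(C(=O)OC)[C@@H]2C | intermediate
19 | 3-methoxy-5-methylphenol | COc1cc(C)cc(O)c1 | starting material
20 | 3-methoxy-5-methylphenyl isopropylcarbamate | COc1cc(C)cc(OC(=O)NC(C)C)c1 | intermediate
21 | 3-methoxy-5-methylphenyl N-(tert-butyldimethylsilyl)-N-isopropylcarbamate | COc1cc(C)cc(OC(=O)N(C(C)C)[Si](C)(C)C(C)(C)C)c1 | intermediate
22 | 2-lithio-3-methoxy-5-methylphenyl N-(tert-butyldimethylsilyl)-N-isopropylcarbamate | COc1cc(C)cc(OC(=O)N(C(C)C)[Si](C)(C)C(C)(C)C)c1[Li] | intermediate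
23 | 3-methoxy-5-methyl-2-(trimethylsilyl)phenyl N-(tert-butyldimethylsilyl)-N-isopropylcarbamate | COc1cc(C)cc(OC(=O)N(C(C)C)[Si](C)(C)C(C)(C)C)c1[Si](C)(C)C | intermediate
24 | 3-methoxy-5-methyl-2-(trimethylsilyl)phenyl isopropylcarbamate | COc1cc(C)cc(OC(=O)NC(C)C)c1[Si](C)(C)C | intermediate
25 | 3-methoxy-5-methyl-2-(trimethylsilyl)phenol | COc1cc(C)cc(O)c1[Si](C)(C)C | intermediate
26 | 3-methoxy-5-methyl-2-(trimethylsilyl)phenyl trifluoromethanesulfonate | COc1cc(C)cc(OS(=O)(=O)C(F)(F)F)c1[Si](C)(C)C | intermediate
27 | 3-methoxy-5-methylbenzyne | COC1=CC(C)=CC#C1 | intermediate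
28 | bridged lactone: [4+2] adduct of 27 across C3 and C6 of pyrone 18 (benzo-fused 2-oxabicyclo[2.2.2]octadien-3-one, bridgehead centres as a mixture) | COc1cc(OC)c2c(c1C13OC(=O)C(OC)(C=C1)c1c(OC)cc(C)cc13)C[C@H](C)N(C(=O)OC)[C@@H]2C | intermediate
29 | methyl (1R,3S)-5-(4,5-dimethoxy-7-methylnaphthalen-1-yl)-6,8-dimethoxy-1,3-dimethyl-3,4-dihydroisoquinoline-2(1H)-carboxylate | COc1cc(OC)c2c(c1-c1ccc(OC)c3c(OC)cc(C)cc13)C[C@H](C)N(C(=O)OC)[C@@H]2C | intermediate
30 | (1R,3S)-5-(4,5-dimethoxy-7-methylnaphthalen-1-yl)-6,8-dimethoxy-1,2,3-trimethyl-1,2,3,4-tetrahydroisoquinoline | COc1cc(OC)c2c(c1-c1ccc(OC)c3c(OC)cc(C)cc13)C[C@H](C)N(C)[C@@H]2C | target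

## Step count and least certain steps

Total step count: 17. Longest linear sequence: 12 steps (steps 1 to 7, 10, 11, 12, 16, 17). The enyne branch (steps 8 and 9) and the aryne branch (steps 13 to 15) run in parallel.

**Step 16 (key step).**
- *Risk.* The two ortho substituents of the perpendicular isoquinoline ring lie above and below pyrone C6. The cycloaddition may therefore be slower than consumption of the aryne by self-reaction or by adventitious nucleophiles. The orientation could also be incomplete if steric retardation at C6 outweighs the polar bias.
- *Fallback.* It gives up ring construction and makes the axis by Suzuki–Miyaura coupling, setting out from 11 and coming back at 29. 2,4-Dibromoanisole is deprotonated between its two bromine atoms with LiN(iPr)2 in the presence of the lithium dienolate of N,N-diethyl-3-methylbut-2-enamide. The bromomethoxyaryne so formed is attacked by the γ-carbon of the dienolate at the position remote from the methoxy group, and the aryl anion closes onto the amide, giving 5-bromo-8-methoxy-3-methylnaphthalen-1-ol F1. O-Methylation (MeI, K2CO3, acetone) gives 1-bromo-4,5-dimethoxy-7-methylnaphthalene F2. Bromine–lithium exchange (n-BuLi, THF, −78 °C), B(OMe)3 and acidic hydrolysis give (4,5-dimethoxy-7-methylnaphthalen-1-yl)boronic acid F3. This is coupled with 11 (Pd(OAc)2, SPhos, K3PO4, toluene/H2O, 100 °C) to give 29.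

**Step 8.**
- *Risk.* The olefination may show poor geometric selectivity, drifting to the thermodynamically preferred arrangement with the chain trans to the ester. That leaves little of the isomer able to lactonise.
- *Fallback.* It replaces olefination by a stereoretentive coupling of a geometry-defined enol sulfonate, setting out from 11 and coming back at 16. Methyl methoxyacetate undergoes crossed Claisen condensation with methyl formate (NaOMe) to methyl 2-methoxy-3-oxopropanoate F4. Its lithium chelate holds the enolate oxygen cis to the ester, and O-sulfonylation (TsCl, N-methylimidazole, LiOH) gives methyl (E)-2-methoxy-3-(tosyloxy)acrylate F5. In parallel, 11 is coupled with trimethylsilylacetylene (PdCl2(PPh3)2, CuI, Et3N) to methyl (1R,3S)-6,8-dimethoxy-1,3-dimethyl-5-[(trimethylsilyl)ethynyl]-3,4-dihydroisoquinoline-2(1H)-carboxylate F6. Desilylation (K2CO3, MeOH) gives methyl (1R,3S)-5-ethynyl-6,8-dimethoxy-1,3-dimethyl-3,4-dihydroisoquinoline-2(1H)-carboxylate F7. Sonogashira coupling of F7 with F5 (PdCl2(PPh3)2, CuI, iPr2NEt, THF) proceeds with retention at the alkene and gives 16.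

**Step 12.**
- *Risk.* The 5-exo closure may compete because the aryl-bearing alkyne carbon is the more crowded one, or turnover may be sluggish with a mild Lewis acid.
- *Fallback.* It changes from alkyne activation to carbonyl chemistry, setting out from 16 and coming back at 18. Catalytic hydration of the alkyne ((Ph3P)AuCl, AgOTf, wet 1,4-dioxane, 60 °C) places oxygen on the aryl-bearing carbon, which both the donor arene and the acceptor ester make the electrophilic one. This gives methyl (1R,3S)-5-(4,5-dimethoxy-5-oxopent-3-enoyl)-6,8-dimethoxy-1,3-dimethyl-3,4-dihydroisoquinoline-2(1H)-carboxylate F8. DBU in toluene at 80 °C forms the extended enolate, in which the former double bond can rotate, and the enolate oxygen acylates on the ester with loss of methoxide to give 18. Because of that rotation, this path also tolerates either alkene geometry.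

**Step 7.**
- *Risk.* Some iodination may occur at C7, or a second iodination may take place, since both free ring positions are activated by two methoxy groups.
- *Fallback.* It halogenates both positions and removes the unwanted halogen selectively, setting out from 10 and coming back at 16. N-Bromosuccinimide (2 equiv, MeCN) gives methyl (1R,3S)-5,7-dibromo-6,8-dimethoxy-1,3-dimethyl-3,4-dihydroisoquinoline-2(1H)-carboxylate F9. One equivalent of n-BuLi (THF, −78 °C) exchanges the bromine at C7, because the resulting aryllithium is stabilised by two flanking methoxy groups. Quenching with MeOH leaves methyl (1R,3S)-5-bromo-6,8-dimethoxy-1,3-dimethyl-3,4-dihydroisoquinoline-2(1H)-carboxylate F10. Copper-free Sonogashira coupling of F10 with 15 (PdCl2(MeCN)2, XPhos, Cs2CO3, MeCN, 70 °C) gives 16.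

## Further compounds

F1 | step 16 | 5-bromo-8-methoxy-3-methylnaphthalen-1-ol | COc1ccc(Br)c2cc(C)cc(O)c12
F2 | step 16 | 1-bromo-4,5-dimethoxy-7-methylnaphthalene | COc1ccc(Br)c2cc(C)cc(OC)c12
F3 | step 16 | (4,5-dimethoxy-7-methylnaphthalen-1-yl)boronic acid | COc1ccc(B(O)O)c2cc(C)cc(OC)c12
F4 | step 8 | methyl 2-methoxy-3-oxopropanoate | COC(C=O)C(=O)OC
F5 | step 8 | methyl (E)-2-methoxy-3-(tosyloxy)acrylate | Cc1ccc(cc1)S(=O)(=O)O/C=C(/OC)C(=O)OC
F6 | step 8 | methyl (1R,3S)-6,8-dimethoxy-1,3-dimethyl-5-[(trimethylsilyl)ethynyl]-3,4-dihydroisoquinoline-2(1H)-carboxylate | COc1cc(OC)c2c(c1C#C[Si](C)(C)C)C[C@H](C)N(C(=O)OC)[C@@H]2C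
F7 | step 8 | methyl (1R,3S)-5-ethynyl-6,8-dimethoxy-1,3-dimethyl-3,4-dihydroisoquinoline-2(1H)-carboxylate | COc1cc(OC)c2c(c1C#C)C[C@H](C)N(C(=O)OC)[C@@H]2C
F8 | step 12 | methyl (1R,3S)-5-(4,5-dimethoxy-5-oxopent-3-enoyl)-6,8-dimethoxy-1,3-dimethyl-3,4-dihydroisoquinoline-2(1H)-carboxylate | COc1cc(OC)c2c(c1C(=O)CC=C(OC)C(=O)OC)C[C@H](C)N(C(=O)OC)[C@@H]2C
F9 | step 7 | methyl (1R,3S)-5,7-dibromo-6,8-dimethoxy-1,3-dimethyl-3,4-dihydroisoquinoline-2(1H)-carboxylate | COc1c(Br)c(OC)c2c(c1Br)C[C@H](C)N(C(=O)OC)[C@@H]2C
F10 | step 7 | methyl (1R,3S)-5-bromo-6,8-dimethoxy-1,3-dimethyl-3,4-dihydroisoquinoline-2(1H)-carboxylate | COc1cc(OC)c2c(c1Br)C[C@H](C)N(C(=O)OC)[C@@H]2C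
A1 | alternative 1 | methyl acetoacetate | COC(=O)CC(C)=O
A2 | alternative 1 | methyl (5S)-5-[(tert-butoxycarbonyl)amino]-2-(4,5-dimethoxy-7-methylnaphthalen-1-yl)hex-2-enoate | COC(=O)C(=CC[C@H](C)NC(=O)OC(C)(C)C)c1ccc(OC)c2c(OC)cc(C)cc12
A3 | alternative 1 | methyl 2-[(2S)-2-(tert-butoxycarbonylamino)propyl]-3-(4,5-dimethoxy-7-methylnaphthalen-1-yl)-4,6-dioxocyclohexane-1-carboxylate (ring centres as a mixture) | COC(=O)C1C(=O)CC(=O)C(c2ccc(OC)c3c(OC)cc(C)cc23)C1C[C@H](C)NC(=O)OC(C)(C)C
A4 | alternative 2 | methyl 2-{[(1R,3S)-6,8-dimethoxy-1,2,3-trimethyl-1,2,3,4-tetrahydroisoquinolin-5-yl]methyl}-6-methoxy-4-methylbenzoate | COC(=O)c1c(OC)cc(C)cc1Cc1c(OC)cc(OC)c2c1C[C@H](C)N(C)[C@@H]2C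
A5 | alternative 2 | methyl acrylate | C=CC(=O)OC
A6 | alternative 2 | methyl 4-[(1R,3S)-6,8-dimethoxy-1,2,3-trimethyl-1,2,3,4-tetrahydroisoquinolin-5-yl]-8-methoxy-6-methyl-1-oxo-1,2,3,4-tetrahydronaphthalene-2-carboxylate (new ring centres as a mixture) | COC(=O)C1CC(c2c(OC)cc(OC)c3c2C[C@H](C)N(C)[C@@H]3C)c2cc(C)cc(OC)c2C1=O
A7 | alternative 3 | (1R)-1-[2-allyl-3-(4,5-dimethoxy-7-methylnaphthalen-1-yl)-4,6-dimethoxyphenyl]ethan-1-amine | C=CCc1c(-c2ccc(OC)c3c(OC)cc(C)cc23)c(OC)cc(OC)c1[C@@H](C)N
A8 | alternative 3 | (1R,3S)-5-(4,5-dimethoxy-7-methylnaphthalen-1-yl)-6,8-dimethoxy-1,3-dimethyl-1,2,3,4-tetrahydroisoquinoline | COc1cc(OC)c2c(c1-c1ccc(OC)c3c(OC)cc(C)cc13)C[C@H](C)N[C@@H]2C
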